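**Retrosynthetic overview**
1. Stenophyllol B ⇐ octamethyl ether 22 (BBr3) ⇐ eight-membered ring by intramolecular Friedel–Crafts alkylation of ring B (the 3,5-dioxygenated aryl on dihydrofuran C-3) by a 4-methoxybenzylic cation ⇐ all-trans 1-aroylindane 20.
2. Five-membered carbocycle of 20 ⇐ ring expansion (three → five atoms) of donor–acceptor cyclopropane 18: the bond between the aroyl-bearing carbon and the 4-methoxyphenyl-bearing carbon opens, and the ipso/ortho carbon pair of the geminal resorcinol ring (ring A) is inserted.
3. Enabling feature: in the indane, the CH bearing the 4-hydroxyphenyl group is a para-oxygen-stabilised benzylic carbon bonded to the ring A carbon that is ortho and para to the two ring A oxygens; the indane CH at the other end carries the exocyclic diarylmethine carbon, which can be held as an aroyl acceptor (ring C = benzo ring of the benzofuran).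
4. Cyclopropane 18 ⇐ sulfonium ylide from enantiopure benzofuranylmethyl bromide 11 + α-aryl chalcone 16 (from deoxybenzoin 14 and anisaldehyde); 11 ⇐ 2,3-diarylbenzofuran ester 6 (cyclodehydration, C–H arylation) by hydrogenation, epimerisation and resolution.
5. Order of ring formation: furan ring (then reduced to the trans-dihydrofuran) → cyclopropane → five-membered carbocycle (key step) → eight-membered ring.

Key step: step 12

Assumption: in step 11 the ylide is taken to react through the rotamer with the sulfonium group turned away from the dihydrofuran ring and on the face opposite the 3-aryl group; this steric model is the only basis for the configuration drawn at the benzofuranyl-bearing carbon of 18.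

**Route**

Step 1
Reactants: 1 methyl 3-hydroxy-5-methoxybenzoate; 2 2-bromo-1-(3,5-dimethoxyphenyl)ethan-1-one
Product: 3 aryloxy ketone
Conditions: K2CO3, acetone, reflux
Reagents that add atoms: none
Why: Williamson O-alkylation of the phenoxide at a primary α-bromo ketone (SN2), with no stereocentre formed.

Step 2
Reactants: 3 aryloxy ketone
Product: 4 3-arylbenzofuran ester
Conditions: Bi(OTf)3 (10 mol%), ClCH2CH2Cl, 80 °C
Reagents that add atoms: none
Why: Acid-catalysed cyclodehydration (intramolecular Friedel–Crafts hydroxyalkylation, then loss of water) should close the furan ring at the phenol ortho carbon that is para to the methoxy group, the more activated of the two ortho positions.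

Step 3
Reactants: 4 3-arylbenzofuran ester; 5 4-bromoanisole
Product: 6 2,3-diarylbenzofuran ester
Conditions: Pd(OAc)2 (5 mol%), PCy3·HBF4 (10 mol%), PivOH (30 mol%), K2CO3, DMA, 110 °C
Reagents that add atoms: none
Why: Palladium-catalysed direct C–H arylation (concerted metalation–deprotonation) at furan C-2, the only free and most acidic heteroaryl position.

Step 4
Reactants: 6 2,3-diarylbenzofuran ester
Product: 7 racemic 2,3-cis-dihydrobenzofuran ester
Conditions: H2 (30 bar), Pd(OH)2 on carbon, EtOAc/MeOH, 40 °C, stopped at full conversion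
Reagents that add atoms: none
Why: Heterogeneous hydrogenation adds H2 syn across the furan double bond, which sets C-2 and C-3 cis (racemic).

Step 5
Reactants: 7 racemic 2,3-cis-dihydrobenzofuran ester
Product: 8 racemic 2,3-trans-dihydrobenzofuran ester
Conditions: CF3CO2H/CH2Cl2 (1:9), 25 °C
Reagents that add atoms: none
Why: Acid reversibly ionises the 4-methoxybenzylic C-2–O bond (ring opening to the benzylic cation and re-closure by the phenol), so C-2 should equilibrate to the more stable trans isomer while C-3 is untouched.

Step 6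
Reactants: 8 racemic 2,3-trans-dihydrobenzofuran ester
Product: 9 (2R,3R)-dihydrobenzofuran ester
Conditions: preparative SFC on an amylose tris(3,5-dimethylphenylcarbamate) phase, CO2/MeOH
Reagents that add atoms: none
Why: Chromatographic resolution on a chiral stationary phase separates the two trans enantiomers, and the (2R,3R) enantiomer (to be identified by X-ray or ECD) supplies the absolute configuration of both dihydrofuran centres.

Step 7
Reactants: 9 (2R,3R)-dihydrobenzofuran ester
Product: 10 (2R,3R)-benzofuranylmethanol
Conditions: LiAlH4, THF, 0 °C; aqueous NaOH work-up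
Reagents that add atoms: none
Why: Hydride reduction of the methyl ester to the primary alcohol, with the two stereocentres not involved.

Step 8
Reactants: 10 (2R,3R)-benzofuranylmethanol
Product: 11 (2R,3R)-benzofuranylmethyl bromide
Conditions: CBr4, PPh3, CH2Cl2, 0 °C
Reagents that add atoms: tetrabromomethane, BrC(Br)(Br)Br
Why: Appel bromination under neutral conditions, chosen to spare the acid-labile 2-aryl dihydrofuran ether.

Step 9
Reactants: 12 1-(4-methoxyphenyl)ethan-1-one; 13 1-bromo-3,5-dimethoxybenzene
Product: 14 deoxybenzoin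
Conditions: Pd(OAc)2 (2 mol%), Xantphos (3 mol%), NaOtBu, toluene, 80 °C
Reagents that add atoms: none
Why: Palladium-catalysed α-arylation of the methyl ketone enolate (Buchwald–Hartwig type), mono-selective with a wide-bite-angle bisphosphine.

Step 10
Reactants: 14 deoxybenzoin; 15 4-methoxybenzaldehyde
Product: 16 (E)-α-aryl chalcone
Conditions: piperidine (0.2 equiv), AcOH (0.2 equiv), toluene, reflux (Dean–Stark)
Reagents that add atoms: none
Why: Knoevenagel-type aldol condensation of the doubly activated methylene with the aldehyde, expected to give the E-alkene, although either alkene isomer serves step 11.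

Step 11
Reactants: 11 (2R,3R)-benzofuranylmethyl bromide; 16 (E)-α-aryl chalcone
Product: 18 cyclopropyl ketone, via thiolanium bromide 17 (not isolated)
Conditions: tetrahydrothiophene (2 equiv), MeCN, 25 °C; then 16 (1.2 equiv), Cs2CO3, 0 → 25 °C
Reagents that add atoms: none
Why: Corey–Chaykovsky cyclopropanation by Michael-initiated ring closure, in which the ylide adds to the enone β-carbon and the enolate displaces tetrahydrothiophene in an invertive 3-exo-tet closure; the benzofuranyl-bearing carbon (S expected) is set by attack on the ylide face remote from the 3-aryl group followed by that inversion, and the other two ring carbons may form as a mixture because step 12 erases them.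

Step 12
Reactants: 18 cyclopropyl ketone
Product: 20 all-trans indanyl ketone, via 1,2-cis ketone 19 (not isolated)
Conditions: Sc(OTf)3 (20 mol%), CH2Cl2/(CF3)2CHOH (4:1), 0 → 25 °C; then DBU (0.5 equiv), 25 °C
Reagents that add atoms: none
Why: Proposed new method: Sc(OTf)3 on the aroyl oxygen heterolyses the cyclopropane bond between the acceptor carbon and the 4-methoxyphenyl-bearing carbon to a benzylic cation/enolate zwitterion, and the 3,5-dimethoxyphenyl ring on the enolate carbon attacks the cation through its ortho carbon and rearomatises, so the three-membered ring grows by the two arene carbons into the indane, like a vinylcyclopropane–cyclopentene rearrangement with an arene as the vinyl unit. The closest known reaction types are the acid-catalysed arylative ring opening (Friedel–Crafts alkylation) of donor–acceptor cyclopropanes and the Cloke–Wilson rearrangement, which starts from the same zwitterion and should be reversible here. The five-membered ring closes by cationic Friedel–Crafts alkylation in which the arene C=C becomes endocyclic, the mode of the classic 1,3-diarylpropyl cation to 1-arylindane cyclisation. The benzofuranyl-bearing carbon is not touched and keeps its configuration; the new aryl-bearing centre (indane C-3) is set trans to it in the ring closure of the planar cation, and the α-keto centre (indane C-1) is set by enol protonation and equilibrated by DBU to the trans isomer, so every cyclopropane diastereomer should funnel to one ketone. The step needs cleavage toward the 4-methoxyphenyl-stabilised cation (secured by para oxygen against the meta-oxygenated benzofuranyl side) and five-ring closure by ring A in preference to seven-ring closure by ring B or enolate O-alkylation (favoured ring size; O-alkylation reversible).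

Step 13
Reactants: 20 all-trans indanyl ketone
Product: 21 indanyl carbinol
Conditions: NaBH4, THF/MeOH (4:1), 0 → 25 °C
Reagents that add atoms: none
Why: Borohydride reduction of the aryl ketone gives the benzylic carbinol as a mixture of epimers, which is immaterial because this carbon is ionised in step 14, and the ring stereocentres are not touched.

Step 14
Reactants: 21 indanyl carbinol
Product: 22 octa-O-methylstenophyllol B
Conditions: TsOH·H2O (10 mol%), (CF3)2CHOH/CH2Cl2 (1:1), 2 mM, −20 → 0 °C
Reagents that add atoms: none
Why: Ionisation of the 4-methoxybenzylic alcohol and intramolecular Friedel–Crafts alkylation by the ortho carbon of ring B closes the eight-membered ring, the new diarylmethine centre being set by the ring closure (cation conformer with the 4-methoxyphenyl group eclipsing the indane C–H to minimise allylic 1,3-strain, attacked from the face on which ring B is held), while the trans arrangement on the indane keeps ring C from closing a five-membered ring instead.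

Step 15
Reactants: 22 octa-O-methylstenophyllol B
Product: 23 stenophyllol B
Conditions: BBr3 (20 equiv), CH2Cl2, −78 → 25 °C; then MeOH, H2O
Reagents that add atoms: none
Why: Lewis-acid ether cleavage with BBr3 removes all eight methyl groups as bromomethane, and the dihydrofuran C–O bond, if opened through the 4-oxybenzylic cation, should re-close to the stable trans ring on work-up, so no stereocentre is changed.

**Compound list**
1 | methyl 3-hydroxy-5-methoxybenzoate | COC(=O)c1cc(O)cc(OC)c1 | starting material
2 | 2-bromo-1-(3,5-dimethoxyphenyl)ethan-1-one | COc1cc(OC)cc(C(=O)CBr)c1 | starting material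
3 | methyl 3-[2-(3,5-dimethoxyphenyl)-2-oxoethoxy]-5-methoxybenzoate | COC(=O)c1cc(OC)cc(OCC(=O)c2cc(OC)cc(OC)c2)c1 | intermediate
4 | methyl 3-(3,5-dimethoxyphenyl)-6-methoxy-1-benzofuran-4-carboxylate | COC(=O)c1cc(OC)cc2occ(-c3cc(OC)cc(OC)c3)c12 | intermediate
5 | 4-bromoanisole (1-bromo-4-methoxybenzene) | COc1ccc(Br)cc1 | starting material
6 | methyl 3-(3,5-dimethoxyphenyl)-6-methoxy-2-(4-methoxyphenyl)-1-benzofuran-4-carboxylate | COC(=O)c1cc(OC)cc2oc(-c3ccc(OC)cc3)c(-c3cc(OC)cc(OC)c3)c12 | intermediate
7 | rac-methyl (2R,3S)-3-(3,5-dimethoxyphenyl)-6-methoxy-2-(4-methoxyphenyl)-2,3-dihydro-1-benzofuran-4-carboxylate (2,3-cis, racemic; one enantiomer drawn) | COC(=O)c1cc(OC)cc2O[C@@H](c3ccc(OC)cc3)[C@@H](c3cc(OC)cc(OC)c3)c12 | intermediate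
8 | rac-methyl (2R,3R)-3-(3,5-dimethoxyphenyl)-6-methoxy-2-(4-methoxyphenyl)-2,3-dihydro-1-benzofuran-4-carboxylate (2,3-trans, racemic; one enantiomer drawn) | COC(=O)c1cc(OC)cc2O[C@@H](c3ccc(OC)cc3)[C@H](c3cc(OC)cc(OC)c3)c12 | intermediate
9 | methyl (2R,3R)-3-(3,5-dimethoxyphenyl)-6-methoxy-2-(4-methoxyphenyl)-2,3-dihydro-1-benzofuran-4-carboxylate (single enantiomer) | COC(=O)c1cc(OC)cc2O[C@@H](c3ccc(OC)cc3)[C@H](c3cc(OC)cc(OC)c3)c12 | intermediate
10 | [(2R,3R)-3-(3,5-dimethoxyphenyl)-6-methoxy-2-(4-methoxyphenyl)-2,3-dihydro-1-benzofuran-4-yl]methanol | OCc1cc(OC)cc2O[C@@H](c3ccc(OC)cc3)[C@H](c3cc(OC)cc(OC)c3)c12 | intermediate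
11 | (2R,3R)-4-(bromomethyl)-3-(3,5-dimethoxyphenyl)-6-methoxy-2-(4-methoxyphenyl)-2,3-dihydro-1-benzofuran | BrCc1cc(OC)cc2O[C@@H](c3ccc(OC)cc3)[C@H](c3cc(OC)cc(OC)c3)c12 | intermediate
12 | 1-(4-methoxyphenyl)ethan-1-one | COc1ccc(C(C)=O)cc1 | starting material
13 | 1-bromo-3,5-dimethoxybenzene | COc1cc(Br)cc(OC)c1 | starting material
14 | 2-(3,5-dimethoxyphenyl)-1-(4-methoxyphenyl)ethan-1-one | COc1ccc(C(=O)Cc2cc(OC)cc(OC)c2)cc1 | intermediate
15 | 4-methoxybenzaldehyde | COc1ccc(C=O)cc1 | starting material
16 | (E)-2-(3,5-dimethoxyphenyl)-1,3-bis(4-methoxyphenyl)prop-2-en-1-one | COc1ccc(/C=C(/C(=O)c2ccc(OC)cc2)c2cc(OC)cc(OC)c2)cc1 | intermediate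
17 | 1-{[(2R,3R)-3-(3,5-dimethoxyphenyl)-6-methoxy-2-(4-methoxyphenyl)-2,3-dihydro-1-benzofuran-4-yl]methyl}thiolan-1-ium bromide (not isolated) | [Br-].C1CC[S+](C1)Cc1cc(OC)cc2O[C@@H](c3ccc(OC)cc3)[C@H](c3cc(OC)cc(OC)c3)c12 | intermediate
18 | (4-methoxyphenyl){(3S)-1-(3,5-dimethoxyphenyl)-3-[(2R,3R)-3-(3,5-dimethoxyphenyl)-6-methoxy-2-(4-methoxyphenyl)-2,3-dihydro-1-benzofuran-4-yl]-2-(4-methoxyphenyl)cyclopropyl}methanone (C-1/C-2 epimers all usable; the (1R,2S,3S) isomer with 2,3-trans aryl groups is drawn) | COc1ccc([C@@H]2[C@@H](c3cc(OC)cc4O[C@@H](c5ccc(OC)cc5)[C@H](c5cc(OC)cc(OC)c5)c34)[C@@]2(C(=O)c2ccc(OC)cc2)c2cc(OC)cc(OC)c2)cc1 | intermediate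
19 | (4-methoxyphenyl){(1R,2R,3S)-2-[(2R,3R)-3-(3,5-dimethoxyphenyl)-6-methoxy-2-(4-methoxyphenyl)-2,3-dihydro-1-benzofuran-4-yl]-4,6-dimethoxy-3-(4-methoxyphenyl)-2,3-dihydro-1H-inden-1-yl}methanone (1,2-cis, 2,3-trans; not isolated) | COc1ccc([C@H]2c3c(OC)cc(OC)cc3[C@H](C(=O)c3ccc(OC)cc3)[C@@H]2c2cc(OC)cc3O[C@@H](c4ccc(OC)cc4)[C@H](c4cc(OC)cc(OC)c4)c23)cc1 | intermediate
20 | (4-methoxyphenyl){(1S,2R,3S)-2-[(2R,3R)-3-(3,5-dimethoxyphenyl)-6-methoxy-2-(4-methoxyphenyl)-2,3-dihydro-1-benzofuran-4-yl]-4,6-dimethoxy-3-(4-methoxyphenyl)-2,3-dihydro-1H-inden-1-yl}methanone (1,2-trans, 2,3-trans) | COc1ccc([C@H]2c3c(OC)cc(OC)cc3[C@@H](C(=O)c3ccc(OC)cc3)[C@@H]2c2cc(OC)cc3O[C@@H](c4ccc(OC)cc4)[C@H](c4cc(OC)cc(OC)c4)c23)cc1 | intermediate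
21 | (4-methoxyphenyl){(1S,2R,3S)-2-[(2R,3R)-3-(3,5-dimethoxyphenyl)-6-methoxy-2-(4-methoxyphenyl)-2,3-dihydro-1-benzofuran-4-yl]-4,6-dimethoxy-3-(4-methoxyphenyl)-2,3-dihydro-1H-inden-1-yl}methanol (both carbinol epimers) | COc1ccc([C@H]2c3c(OC)cc(OC)cc3[C@@H](C(O)c3ccc(OC)cc3)[C@@H]2c2cc(OC)cc3O[C@@H](c4ccc(OC)cc4)[C@H](c4cc(OC)cc(OC)c4)c23)cc1 | intermediate
22 | octa-O-methylstenophyllol B (all eight phenols as methyl ethers; ring system and configuration of the target) | COc1ccc([C@H]2c3c(OC)cc(OC)cc3[C@H]3[C@H](c4ccc(OC)cc4)c4c(OC)cc(OC)cc4[C@@H]4c5c(cc(OC)cc5[C@H]23)O[C@H]4c2ccc(OC)cc2)cc1 | intermediate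
23 | stenophyllol B | Oc1ccc([C@H]2c3c(O)cc(O)cc3[C@H]3[C@H](c4ccc(O)cc4)c4c(O)cc(O)cc4[C@@H]4c5c(cc(O)cc5[C@H]23)O[C@H]4c2ccc(O)cc2)cc1 | target

Total step count: 15. Longest linear sequence: 13 steps (steps 1–8, then 11–15).

**Steps most likely to fail**

1. Step 12 (proposed new method). The ring-opened zwitterion may be diverted before the Friedel–Crafts closure: by proton loss next to the cation (an open-chain styrene and, on re-protonation, loss of configuration at the benzofuranyl-bearing carbon), by seven-membered closure through ring B, or by stalling at the O-alkylated stage. The fallback uses known chemistry, sets out from 18 and returns at 20. Homo-conjugate ring opening of the cyclopropyl ketone with Me3SiI (CH2Cl2, −40 °C, then aqueous NaHCO3) should place iodide on the 4-methoxyphenyl-bearing carbon and give the γ-iodo ketone F1. Without purification, F1 is cyclised by a silver-promoted intramolecular Friedel–Crafts alkylation (AgOTf, 2,6-di-tert-butylpyridine, CH2Cl2, −40 °C), and the crude ketone is equilibrated with DBU as in step 12 to reach 20. Opening and closing are thus separated, and the closure runs under buffered, non-protic conditions.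

2. Step 14. Elimination of the secondary benzylic cation to the exocyclic styrene may outrun the slow eight-membered closure. Re-protonation from the less hindered face would then allow five-membered closure by ring C. The fallback sets out from 20 and returns at 22. Bradsher-type cyclodehydration of the ketone (TfOH, (CF3)2CHOH, 0 °C: intramolecular hydroxyalkylation of ring B, then loss of water) should give the cyclic styrene F2, in which the eight-membered ring is already closed. Ionic hydrogenation of F2 (Et3SiH, CF3CO2H, CH2Cl2, −20 °C) then protonates the indane carbon and delivers hydride to the tertiary, doubly benzylic cation. Elimination there only regenerates F2. Both centres are set in this reduction, and the diastereomers would have to be separated if protonation is not trans-selective.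

3. Step 11. Facial selectivity at the ylide carbon may be poor, conjugate addition to the hindered trisubstituted enone may be sluggish, or the betaine may close through oxygen. The fallback replaces substrate control by reagent control, sets out from 11 and returns at 18. Bromide 11 is alkylated onto (1R,4R,5R)-isothiocineole (NaBF4, CH2Cl2/H2O) to give the chiral sulfonium tetrafluoroborate F3. Its ylide (powdered KOH, MeCN, 0 °C) cyclopropanates 16 with the sulfide controlling the face of the ylide carbon. The antipodal sulfide is used if the (1R,4R,5R) reagent proves mismatched with the substrate bias.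

Further compounds
F1 | step 12 | (3R)-2-(3,5-dimethoxyphenyl)-3-[(2R,3R)-3-(3,5-dimethoxyphenyl)-6-methoxy-2-(4-methoxyphenyl)-2,3-dihydro-1-benzofuran-4-yl]-4-iodo-1,4-bis(4-methoxyphenyl)butan-1-one (mixture at C-2 and C-4) | COc1ccc(C(I)[C@@H](c2cc(OC)cc3O[C@@H](c4ccc(OC)cc4)[C@H](c4cc(OC)cc(OC)c4)c23)C(C(=O)c2ccc(OC)cc2)c2cc(OC)cc(OC)c2)cc1
F2 | step 14 | didehydro-octa-O-methylstenophyllol B (ring double bond between the indane carbon and the bis-aryl carbon of the eight-membered ring) | COc1ccc([C@H]2c3c(OC)cc(OC)cc3C3=C(c4ccc(OC)cc4)c4c(OC)cc(OC)cc4[C@@H]4c5c(cc(OC)cc5[C@H]23)O[C@H]4c2ccc(OC)cc2)cc1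
F3 | step 11 | (1R,4R,5R)-6-{[(2R,3R)-3-(3,5-dimethoxyphenyl)-6-methoxy-2-(4-methoxyphenyl)-2,3-dihydro-1-benzofuran-4-yl]methyl}-4,7,7-trimethyl-6-thiabicyclo[3.2.1]octan-6-ium tetrafluoroborate | F[B-](F)(F)F.C[C@@H]1CC[C@@H]2C[C@H]1[S+](Cc1cc(OC)cc3O[C@@H](c4ccc(OC)cc4)[C@H](c4cc(OC)cc(OC)c4)c13)C2(C)C
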